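The pyran ring (ring C: O1, C2, C3, C4, C4a, C8a) is cut at C3–C2 and at O1–C8a, so that acetaldehyde supplies C2 with its methyl group and O1. The carbon that becomes C4 is carried as a ketone: it makes C3 an enol silane nucleophile and, sitting ortho to C8a on the benzo ring (ring A), activates a C8a–F bond for SNAr. An enantioselective Mukaiyama aldol addition to acetaldehyde and a fluoride-triggered alkoxide SNAr, run in one flask, form both bonds and set C2. The precursor is the achiral enol silane of 2'-fluoro-6'-methoxyacetophenone. The C4 ketone later becomes an o-quinone methide that 1,8-dimethoxynaphthalene attacks trans to the C2 methyl group.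

Key step: step 2

Assumptions: compounds 1, 3 and 9 are catalogue chemicals. Chroman numbering (O1, C2, C3, C4, C4a, C5 to C8, C8a) is used for all intermediates. The target is (2R,4S), with the 2-methyl and 4-aryl groups trans. The catalyst enantiomer in step 2 is assigned from the accepted facial model of this oxazaborolidinone class; should the sense prove reversed, the (S)-tryptophan-derived antipode is used, and the sign of rotation of the known compound 7 serves as the check.

Step 1
Reactants: 1 1-(2-fluoro-6-methoxyphenyl)ethan-1-one
Product: 2 trimethyl{[1-(2-fluoro-6-methoxyphenyl)ethenyl]oxy}silane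
Conditions: TMSOTf (1.2 equiv), Et3N (1.5 equiv), CH2Cl2, 0 °C
Reagents that add atoms: trimethylsilyl trifluoromethanesulfonate, C[Si](C)(C)OS(=O)(=O)C(F)(F)F
Why: Soft enolization of the methyl ketone with TMSOTf/Et3N (silyl enol ether formation) is regiochemically unambiguous because only the methyl group carries α-hydrogens, and no stereocenter is formed.

Step 2
Reactants: 2 trimethyl{[1-(2-fluoro-6-methoxyphenyl)ethenyl]oxy}silane; 3 acetaldehyde
Product: 6 (R)-5-methoxy-2-methylchroman-4-one, via β-silyloxy ketone 4 (not isolated), via ammonium alkoxide 5 (not isolated)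
Conditions: 3 (1.2 equiv), (4R)-2-butyl-4-(1H-indol-3-ylmethyl)-3-(4-methylbenzenesulfonyl)-1,3,2-oxazaborolidin-5-one (20 mol %, from N-tosyl-(R)-tryptophan and n-BuB(OH)2), EtCN, −78 °C, slow addition of 2; then Bu4NF (1.0 equiv), THF, −78 → 0 °C, same flask; AcOH
Reagents that add atoms: none
Why: The boron Lewis acid binds acetaldehyde and the enol silane carbon C3 attacks its Si face through an open transition state (catalytic enantioselective Mukaiyama aldol addition, the closest known reaction type for the C3–C2 bond), silyl transfer giving 4 and fixing C2 as R by catalyst control. Fluoride then cleaves the O–Si bond and the alkoxide oxygen of 5 adds to C8a, ortho to the acyl group, to give a Meisenheimer adduct whose charge rests on the C4 carbonyl; loss of fluoride completes the O1–C8a bond (intramolecular SNAr of an alkoxide on an o-fluoroaryl ketone, a known type of chroman-4-one closure). The pyran ring thus closes as a six-membered ring by addition–elimination at the sp2 carbon C8a (6-endo with respect to the C4a=C8a π bond that carries the activation), and the fluoride expelled from C8a replaces the one used for desilylation, so fluoride is not consumed. C2 is not touched in the ring closure because the C2–O1 bond is never broken, so the configuration set in the aldol stage is retained. The step needs cyclization to outrun retro-aldol cleavage and β-elimination of the alkoxide and needs a single site of substitution; the ketone-activated C–F bond held within reach of a six-membered closure, the low temperature, and the fact that C5 carries only a methoxy group (a far poorer leaving group) should secure both.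

Step 3
Reactants: 6 (R)-5-methoxy-2-methylchroman-4-one
Product: 7 (R)-5-hydroxy-2-methylchroman-4-one
Conditions: BCl3 (1.5 equiv), CH2Cl2, −78 → 0 °C; then aq. NaHCO3
Reagents that add atoms: none
Why: BCl3 chelates between the C4 carbonyl and the peri 5-methoxy oxygen and chloride removes the methyl group (chelation-controlled Lewis acid ether cleavage), which should leave the ring ether O1, on the far side of the carbonyl, and the C2 stereocenter untouched.

Step 4
Reactants: 7 (R)-5-hydroxy-2-methylchroman-4-one
Product: 8 (2R,4S)-2-methylchroman-4,5-diol (cis; any 4R epimer is carried along)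
Conditions: NaBH4 (2 equiv), MeOH, 0 °C; pH 7 buffer; crude 8 used at once
Reagents that add atoms: none
Why: Borohydride reduction of the aryl ketone by axial hydride delivery should give mainly the cis alcohol (4S), and the C4 configuration is of no consequence because this center is ionized in step 5 while C2 is not involved.

Step 5
Reactants: 8 (2R,4S)-2-methylchroman-4,5-diol; 9 1,8-dimethoxynaphthalene
Product: 11 cladonaphchrom A (2R,4S)-4-(4,5-dimethoxynaphthalen-1-yl)-2-methylchroman-5-ol, via o-quinone methide 10 (not isolated)
Conditions: 9 (3 equiv), TsOH·H2O (10 mol %), 4 Å MS, CH2Cl2, 0 °C → rt, slow addition of 8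
Reagents that add atoms: none
Why: Acid-catalyzed loss of water from the benzylic 4-OH, assisted by the 5-OH, gives o-quinone methide 10 (or its protonated benzylic cation), which alkylates 9 at C4, the unhindered position para to a methoxy group (Friedel–Crafts alkylation through an o-quinone methide); the arene should add axially to the half-chair that holds the C2 methyl group pseudo-equatorial, so the new C4 center is S with the aryl group trans to the methyl group under control by C2, an outcome also favored thermodynamically because the peri 5-OH disfavors a pseudo-equatorial aryl group.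

Compound list
1 | 1-(2-fluoro-6-methoxyphenyl)ethan-1-one | CC(=O)c1c(F)cccc1OC | starting material
2 | trimethyl{[1-(2-fluoro-6-methoxyphenyl)ethenyl]oxy}silane | C=C(O[Si](C)(C)C)c1c(F)cccc1OC | intermediate
3 | acetaldehyde | CC=O | starting material
4 | (R)-1-(2-fluoro-6-methoxyphenyl)-3-[(trimethylsilyl)oxy]butan-1-one | C[C@H](CC(=O)c1c(F)cccc1OC)O[Si](C)(C)C | intermediate (not isolated)
5 | tetrabutylammonium (R)-4-(2-fluoro-6-methoxyphenyl)-4-oxobutan-2-olate | C[C@@H]([O-])CC(=O)c1c(F)cccc1OC.CCCC[N+](CCCC)(CCCC)CCCC | intermediate (not isolated)
6 | (R)-5-methoxy-2-methylchroman-4-one | C[C@@H]1CC(=O)c2c(OC)cccc2O1 | intermediate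
7 | (R)-5-hydroxy-2-methylchroman-4-one | C[C@@H]1CC(=O)c2c(O)cccc2O1 | intermediate
8 | (2R,4S)-2-methylchroman-4,5-diol | C[C@@H]1C[C@H](O)c2c(O)cccc2O1 | intermediate
9 | 1,8-dimethoxynaphthalene | COc1cccc2cccc(OC)c12 | starting material
10 | (R)-2-methyl-2,3-dihydro-5H-chromen-5-one (o-quinone methide) | C[C@@H]1CC=C2C(=O)C=CC=C2O1 | intermediate (not isolated)
11 | cladonaphchrom A, (2R,4S)-4-(4,5-dimethoxynaphthalen-1-yl)-2-methylchroman-5-ol | COc1cccc2c([C@@H]3C[C@@H](C)Oc4cccc(O)c43)ccc(OC)c12 | target

Total step count: 5. Longest linear sequence: 5 steps (1 to 11).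

Steps most likely to fail

Step 2. After desilylation the alkoxide may undergo retro-aldol cleavage (with re-addition outside catalyst control) or β-elimination faster than it closes the ring. The chromanone formed may also open and reclose at O1–C2 under the basic fluoride. Either process would erode enantiopurity or mass balance. The fallback sets out from 1 and comes back at 6. Compound 1 is condensed with ethyl acetate (NaH, THF, reflux; Claisen condensation) to give 1-(2-fluoro-6-methoxyphenyl)butane-1,3-dione F1, which is not isolated. On heating in DMF at 100 °C its enolate oxygen displaces fluoride at C8a to give 5-methoxy-2-methyl-4H-chromen-4-one F2. The same two bonds are thus still formed in one operation, now without a stereocenter. C2 is then set by the known copper hydride asymmetric conjugate reduction of chromones (Cu(OAc)2, DTBM-SEGPHOS, (EtO)2MeSiH, t-BuOH, toluene, 0 °C), with the ligand antipode chosen to deliver hydride to the face of C2 that gives the R product 6.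

Step 5. The o-quinone methide may alkylate the electron-rich phenol ring of another molecule of 8 or of the product (oligomerization), the naphthalene may be alkylated twice, or facial selectivity at C4 may be insufficient. The fallback sets out from 8 and comes back at 11. Compound 8 is acetylated on both oxygens (Ac2O, pyridine, DMAP) to (2R,4S)-2-methylchroman-4,5-diyl diacetate F3. BF3·OEt2 in CH2Cl2 at −40 °C ionizes only the benzylic acetate, while the aryl acetate lowers the nucleophilicity of ring A and blocks quinone methide formation. Alkylation of 9 (3 equiv) under these colder, kinetically controlled conditions should give (2R,4S)-4-(4,5-dimethoxynaphthalen-1-yl)-2-methylchroman-5-yl acetate F4. K2CO3 in MeOH then frees the phenol to give 11.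

Step 3. The Lewis acid may open and reclose the pyran ring at O1–C2 through the boron enolate, with loss of configuration at C2, or may cleave the ring ether. The fallback sets out from 1 and comes back at 7, replacing the methyl ether by a benzyl ether that is removed under neutral conditions. Compound 1 is demethylated with BBr3 (CH2Cl2, −78 → 0 °C) to 1-(2-fluoro-6-hydroxyphenyl)ethan-1-one F5 and benzylated (BnBr, K2CO3, DMF) to 1-[2-(benzyloxy)-6-fluorophenyl]ethan-1-one F6. TMSOTf/Et3N converts this into {[1-(2-(benzyloxy)-6-fluorophenyl)ethenyl]oxy}trimethylsilane F7. Under the conditions of step 2 with acetaldehyde this should give (R)-1-[2-(benzyloxy)-6-fluorophenyl]-3-[(trimethylsilyl)oxy]butan-1-one F8 and then tetrabutylammonium (R)-4-[2-(benzyloxy)-6-fluorophenyl]-4-oxobutan-2-olate F9, neither isolated, and finally (R)-5-(benzyloxy)-2-methylchroman-4-one F10. Hydrogenolysis (H2, palladium on carbon, EtOAc, rt) gives 7.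

Further compounds
F1 | step 2 | 1-(2-fluoro-6-methoxyphenyl)butane-1,3-dione | CC(=O)CC(=O)c1c(F)cccc1OC
F2 | step 2 | 5-methoxy-2-methyl-4H-chromen-4-one | CC1=CC(=O)c2c(OC)cccc2O1
F3 | step 5 | (2R,4S)-2-methylchroman-4,5-diyl diacetate | C[C@@H]1C[C@H](OC(C)=O)c2c(OC(C)=O)cccc2O1
F4 | step 5 | (2R,4S)-4-(4,5-dimethoxynaphthalen-1-yl)-2-methylchroman-5-yl acetate | COc1cccc2c([C@@H]3C[C@@H](C)Oc4cccc(OC(C)=O)c43)ccc(OC)c12
F5 | step 3 | 1-(2-fluoro-6-hydroxyphenyl)ethan-1-one | CC(=O)c1c(F)cccc1O
F6 | step 3 | 1-[2-(benzyloxy)-6-fluorophenyl]ethan-1-one | CC(=O)c1c(F)cccc1OCc1ccccc1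
F7 | step 3 | {[1-(2-(benzyloxy)-6-fluorophenyl)ethenyl]oxy}trimethylsilane | C=C(O[Si](C)(C)C)c1c(F)cccc1OCc1ccccc1
F8 | step 3 | (R)-1-[2-(benzyloxy)-6-fluorophenyl]-3-[(trimethylsilyl)oxy]butan-1-one | C[C@H](CC(=O)c1c(F)cccc1OCc1ccccc1)O[Si](C)(C)C
F9 | step 3 | tetrabutylammonium (R)-4-[2-(benzyloxy)-6-fluorophenyl]-4-oxobutan-2-olate | C[C@@H]([O-])CC(=O)c1c(F)cccc1OCc1ccccc1.CCCC[N+](CCCC)(CCCC)CCCC
F10 | step 3 | (R)-5-(benzyloxy)-2-methylchroman-4-one | C[C@@H]1CC(=O)c2c(OCc3ccccc3)cccc2O1
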